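**Retrosynthetic overview**
1. The last bond made is the side-chain ester C–O, by Steglich acylation of (R)-shikonin 21 with 3-acetoxy-3-methylbutanoic acid 24. The two phenols of ring A (C5–C8) are freed from MOM ethers one step earlier.
2. Ring B (the quinone ring C1–C4, C4a, C8a) is built onto ring A by a silicon-tethered Dötz benzannulation. The aryl carbene carbon (C1, already on C8a), a terminal alkyne (C2, C3) and one CO ligand (C4) combine, forming C1–C2, C3–C4 and C4–C4a in one operation.
3. Enabling feature: the carbinol oxygen on C1' of the side chain and the oxygen on C1 of ring B are 1,3-related through C2. One i-Pr2Si atom can therefore bridge them in a six-membered 1,3,2-dioxasilin ring, which forces the substituted alkyne carbon onto the carbene carbon. Ring A offers only one free ortho carbon (the future C4a).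
4. Fragments: chromium acylate 6 comes from hydroquinone (MOM ethers, ortho-lithiation, Cr(CO)6). (R)-Enynol 14 comes from 4-methylpent-3-enoic acid via a Weinreb ynone and a Noyori transfer hydrogenation, which sets the only stereocentre.
5. Ring order: ring A is bought, the dioxasilin ring and ring B form together in step 8, and the dioxasilin ring is removed in step 9.

Key step: step 8

Assumption: 4-methylpent-3-enoic acid and 3-hydroxy-3-methylbutanoic acid are taken as commercial; locants are those of naphthalene-1,4-dione with the side chain on C2; in SMILES, CO ligands are written Cr=C=O and the η6 bond in 17 as a dot.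

**Step 1**
Reactants: 1 hydroquinone
Product: 2 1,4-bis(methoxymethoxy)benzene
Conditions: NaH, MOMCl, DMF, 0 °C to rt
Reagents that add atoms: chloromethyl methyl ether (MOMCl), COCCl
Why: Williamson ether synthesis on the bis-phenoxide gives the bis-MOM ether, whose acetal oxygens later direct lithiation and come off under mild acid.

**Step 2**
Reactants: 2 1,4-bis(methoxymethoxy)benzene; 3 hexacarbonylchromium Cr(CO)6
Product: 6 tetramethylammonium pentacarbonyl{[2,5-bis(methoxymethoxy)phenyl](oxido)methylidene}chromate, via aryllithium 4 (not isolated), via lithium acylate 5 (not isolated)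
Conditions: n-BuLi, TMEDA, Et2O, 0 °C; Cr(CO)6, 0 °C to rt; Me4NBr, degassed H2O, extraction into CH2Cl2
Reagents that add atoms: tetramethylammonium bromide, C[N+](C)(C)C.[Br-]; n-butyllithium, [Li]CCCC (lithium stays only in 4 and 5)
Why: Directed ortho-metalation (all four ring hydrogens are equivalent, so one aryllithium results) followed by the Fischer carbene route, in which the aryllithium adds to a CO ligand of Cr(CO)6, puts the future C1 on ring A, and cation exchange gives a storable acylate salt.

**Step 3**
Reactants: 7 4-methylpent-3-enoic acid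
Product: 9 N-methoxy-N,4-dimethylpent-3-enamide, via acyl imidazolide 8 (not isolated)
Conditions: CDI, CH2Cl2, 0 °C to rt; MeNH(OMe)·HCl, rt
Reagents that add atoms: N,O-dimethylhydroxylamine hydrochloride, CNOC.Cl; 1,1'-carbonyldiimidazole, O=C(n1ccnc1)n1ccnc1 (its imidazole stays only in 8)
Why: Amide coupling through the acyl imidazolide runs without strong base, so the β,γ-double bond should not move into conjugation.

**Step 4**
Reactants: 9 N-methoxy-N,4-dimethylpent-3-enamide; 10 trimethylsilylacetylene
Product: 12 6-methyl-1-(trimethylsilyl)hept-5-en-1-yn-3-one, via lithium acetylide 11 (not isolated)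
Conditions: 10, n-BuLi, THF, −78 °C; then 9, −78 to −20 °C; cold aq NH4Cl
Reagents that add atoms: n-butyllithium, [Li]CCCC (lithium stays only in 11)
Why: Weinreb ketone synthesis, in which the chelated tetrahedral adduct holds until the cold quench, so a single acetylide addition gives the ynone.

**Step 5**
Reactants: 12 6-methyl-1-(trimethylsilyl)hept-5-en-1-yn-3-one
Product: 13 (3R)-6-methyl-1-(trimethylsilyl)hept-5-en-1-yn-3-ol
Conditions: Ru[(R,R)-TsNCH(Ph)CH(Ph)NH](p-cymene) (1 mol %), i-PrOH, rt
Reagents that add atoms: none
Why: Noyori asymmetric transfer hydrogenation of an alkynyl ketone, in which the alkynyl group takes the place of the aryl group in the six-membered hydride-transfer transition state so that the (R,R)-ligand should deliver hydride to the face that gives the R alcohol, and the base-free medium leaves the β,γ-alkene in place.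

**Step 6**
Reactants: 13 (3R)-6-methyl-1-(trimethylsilyl)hept-5-en-1-yn-3-ol
Product: 14 (3R)-6-methylhept-5-en-1-yn-3-ol
Conditions: K2CO3 (cat.), MeOH, 0 °C to rt
Reagents that add atoms: none
Why: Protodesilylation of the C(sp)–Si bond by catalytic methoxide frees the terminal alkyne without touching the carbinol centre.

**Step 7**
Reactants: 14 (3R)-6-methylhept-5-en-1-yn-3-ol
Product: 15 chloro{[(3R)-6-methylhept-5-en-1-yn-3-yl]oxy}diisopropylsilane
Conditions: i-Pr2SiCl2 (1.1 equiv), Et3N, CH2Cl2, 0 °C, slow addition of 14; filtration under Ar, used crude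
Reagents that add atoms: dichlorodiisopropylsilane, CC(C)[Si](Cl)(Cl)C(C)C
Why: Silyl ether formation stops after one chloride because the second substitution at the diisopropyl-substituted silicon is much slower, which is the standard first half of a temporary silicon tether.

**Step 8**
Reactants: 6 tetramethylammonium pentacarbonyl{[2,5-bis(methoxymethoxy)phenyl](oxido)methylidene}chromate; 15 chloro{[(3R)-6-methylhept-5-en-1-yn-3-yl]oxy}diisopropylsilane
Product: 18 (4R)-2,2-diisopropyl-7,10-bis(methoxymethoxy)-4-(3-methylbut-2-enyl)-4H-naphtho[1,2-d][1,3,2]dioxasilin-6-ol, via siloxycarbene complex 16 (not isolated), via tricarbonylchromium naphthol complex 17 (not isolated)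
Conditions: CH2Cl2, −20 to 0 °C; dilution with THF to 0.01 M, 50 °C, Ar; then air, Et2O, rt, filtration through Et3N-washed silica
Reagents that add atoms: none
Why: The acylate oxygen of 6 displaces chloride from 15 to give siloxycarbene 16, which loses one cis CO (assisted by the ortho OMOM oxygen) and binds its own alkyne. Because only the O–Si–O bridge joins the carbene oxygen to the propargylic carbon, the alkyne can insert into Cr=C in one sense only, its substituted carbon bonding to the carbene carbon (C1–C2), which closes the six-membered 1,3,2-dioxasilin ring and overrides the steric rule that would put the substituent of a free terminal alkyne next to the CO-derived carbon. The vinylcarbene so formed inserts a CO ligand at the former terminal alkyne carbon (C3–C4), and the chromium-bound dienylketene closes ring B by 6π electrocyclisation of the ketene carbon onto the aryl ring (C4–C4a), after which tautomerisation gives naphthol complex 17 and air strips the metal. The closest known reaction type is the Dötz benzannulation in its intramolecular form with the alkyne tethered through the carbene oxygen, including dialkylsilyl-bridged siloxycarbene complexes of alkynols. No stereocentre is created, and the propargylic centre of 15 is neither deprotonated nor ionised under these neutral conditions, so its R configuration is carried through. Site selectivity rests on ring A having a single free ortho carbon (the other bears OMOM), chemoselectivity rests on the alkyne binding chromium far better than the trisubstituted prenyl alkene and on fast CO insertion at chromium in THF, and high dilution holds back intermolecular reaction.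

**Step 9**
Reactants: 18 (4R)-2,2-diisopropyl-7,10-bis(methoxymethoxy)-4-(3-methylbut-2-enyl)-4H-naphtho[1,2-d][1,3,2]dioxasilin-6-ol
Product: 20 2-[(1R)-1-hydroxy-4-methylpent-3-enyl]-5,8-bis(methoxymethoxy)naphthalene-1,4-dione, via hydroquinone 19 (not isolated)
Conditions: Et3N·3HF, THF, 0 °C; pH 7 buffer wash; then Ag2O, Na2SO4, Et2O, rt
Reagents that add atoms: none
Why: Fluoride-driven cleavage of both Si–O bonds removes the tether, and Ag2O oxidation of the freed 1,4-hydroquinone takes place only in ring B since ring A is still a diether, with the carbinol centre untouched.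

**Step 10**
Reactants: 20 2-[(1R)-1-hydroxy-4-methylpent-3-enyl]-5,8-bis(methoxymethoxy)naphthalene-1,4-dione
Product: 21 (R)-shikonin, 5,8-dihydroxy-2-[(1R)-1-hydroxy-4-methylpent-3-enyl]naphthalene-1,4-dione
Conditions: NaHSO4·SiO2, moist CH2Cl2, rt, dark
Reagents that add atoms: none
Why: Acid-catalysed acetal hydrolysis of phenolic MOM ethers on a mild solid acid, helped by the hydrogen bond each freed peri hydroxyl forms to its neighbouring quinone carbonyl, should spare the side-chain alcohol and the prenyl alkene.

**Step 11**
Reactants: 22 3-hydroxy-3-methylbutanoic acid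
Product: 24 3-acetoxy-3-methylbutanoic acid, via mixed anhydride 23 (not isolated)
Conditions: Ac2O, pyridine, DMAP (cat.), CH2Cl2, rt; then H2O/THF, rt
Reagents that add atoms: acetic anhydride, CC(=O)OC(C)=O
Why: DMAP-catalysed acetylation esterifies the tertiary alcohol, and water then cleaves the mixed anhydride at its less hindered acetyl carbonyl to return the free acid.

**Step 12**
Reactants: 21 (R)-shikonin; 24 3-acetoxy-3-methylbutanoic acid
Product: 25 (1R)-1-(5,8-dihydroxy-1,4-dioxo-1,4-dihydronaphthalen-2-yl)-4-methylpent-3-enyl 3-acetoxy-3-methylbutanoate (β-acetoxyisovalerylshikonin)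
Conditions: DCC, DMAP (cat.), CH2Cl2, 0 °C to rt, dark
Reagents that add atoms: none
Why: Steglich esterification acylates only the side-chain alcohol because both phenols of ring A are locked in strong hydrogen bonds to the quinone carbonyls, and the C–O bond at the stereocentre is not broken, so the R configuration is kept.

**Compound list**
1 | hydroquinone | Oc1ccc(O)cc1 | starting material
2 | 1,4-bis(methoxymethoxy)benzene | COCOc1ccc(OCOC)cc1 | intermediate
3 | hexacarbonylchromium Cr(CO)6 | O=C=[Cr](=C=O)(=C=O)(=C=O)(=C=O)=C=O | starting material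
4 | 2,5-bis(methoxymethoxy)phenyllithium | [Li]c1cc(OCOC)ccc1OCOC | intermediate
5 | lithium pentacarbonyl{[2,5-bis(methoxymethoxy)phenyl](oxido)methylidene}chromate | [Li+].[O-]C(c1cc(OCOC)ccc1OCOC)=[Cr](=C=O)(=C=O)(=C=O)(=C=O)=C=O | intermediate
6 | tetramethylammonium pentacarbonyl{[2,5-bis(methoxymethoxy)phenyl](oxido)methylidene}chromate | C[N+](C)(C)C.[O-]C(c1cc(OCOC)ccc1OCOC)=[Cr](=C=O)(=C=O)(=C=O)(=C=O)=C=O | intermediate
7 | 4-methylpent-3-enoic acid | CC(C)=CCC(=O)O | starting material
8 | 1-(imidazol-1-yl)-4-methylpent-3-en-1-one | CC(C)=CCC(=O)n1ccnc1 | intermediate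
9 | N-methoxy-N,4-dimethylpent-3-enamide | CC(C)=CCC(=O)N(C)OC | intermediate
10 | trimethylsilylacetylene | C#C[Si](C)(C)C | starting material
11 | lithium (trimethylsilyl)acetylide | [Li]C#C[Si](C)(C)C | intermediate
12 | 6-methyl-1-(trimethylsilyl)hept-5-en-1-yn-3-one | CC(C)=CCC(=O)C#C[Si](C)(C)C | intermediate
13 | (3R)-6-methyl-1-(trimethylsilyl)hept-5-en-1-yn-3-ol | O[C@H](CC=C(C)C)C#C[Si](C)(C)C | intermediate
14 | (3R)-6-methylhept-5-en-1-yn-3-ol | O[C@H](CC=C(C)C)C#C | intermediate
15 | chloro{[(3R)-6-methylhept-5-en-1-yn-3-yl]oxy}diisopropylsilane | Cl[Si](C(C)C)(C(C)C)O[C@H](CC=C(C)C)C#C | intermediate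
16 | pentacarbonyl{[2,5-bis(methoxymethoxy)phenyl][(diisopropyl{[(3R)-6-methylhept-5-en-1-yn-3-yl]oxy}silyl)oxy]methylidene}chromium | O=C=[Cr](=C=O)(=C=O)(=C=O)(=C=O)=C(O[Si](C(C)C)(C(C)C)O[C@H](CC=C(C)C)C#C)c1cc(OCOC)ccc1OCOC | intermediate
17 | η6-tricarbonylchromium complex of 18 | CC(C)[Si]1(C(C)C)O[C@H](CC=C(C)C)c2cc(O)c3c(OCOC)ccc(OCOC)c3c2O1.O=C=[Cr](=C=O)=C=O | intermediate
18 | (4R)-2,2-diisopropyl-7,10-bis(methoxymethoxy)-4-(3-methylbut-2-enyl)-4H-naphtho[1,2-d][1,3,2]dioxasilin-6-ol | CC(C)[Si]1(C(C)C)O[C@H](CC=C(C)C)c2cc(O)c3c(OCOC)ccc(OCOC)c3c2O1 | intermediate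
19 | 2-[(1R)-1-hydroxy-4-methylpent-3-enyl]-5,8-bis(methoxymethoxy)naphthalene-1,4-diol | O[C@H](CC=C(C)C)c1cc(O)c2c(OCOC)ccc(OCOC)c2c1O | intermediate
20 | 2-[(1R)-1-hydroxy-4-methylpent-3-enyl]-5,8-bis(methoxymethoxy)naphthalene-1,4-dione | O[C@H](CC=C(C)C)C1=CC(=O)c2c(OCOC)ccc(OCOC)c2C1=O | intermediate
21 | (R)-shikonin | O[C@H](CC=C(C)C)C1=CC(=O)c2c(O)ccc(O)c2C1=O | intermediate
22 | 3-hydroxy-3-methylbutanoic acid | CC(C)(O)CC(=O)O | starting material
23 | acetic 3-acetoxy-3-methylbutanoic anhydride | CC(=O)OC(C)(C)CC(=O)OC(C)=O | intermediate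
24 | 3-acetoxy-3-methylbutanoic acid | CC(=O)OC(C)(C)CC(=O)O | intermediate
25 | β-acetoxyisovalerylshikonin | CC(=O)OC(C)(C)CC(=O)O[C@H](CC=C(C)C)C1=CC(=O)c2c(O)ccc(O)c2C1=O | target

**Step count**
- Total step count: 12.
- Longest linear sequence: 9 steps, from 7 to 25 (steps 3 to 10 and step 12).

**Steps most likely to fail**

**Step 8.**
- What may go wrong: O-silylation by the hindered chlorosilane may be slow. The siloxycarbene may hydrolyse or decay before the alkyne inserts. Ring closure may occur without CO insertion, or the prenyl alkene may capture the vinylcarbene.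
- Fallback, from 6 and 14, back at 20. Compound 6 is O-methylated with Me3OBF4 to the methoxycarbene complex pentacarbonyl{[2,5-bis(methoxymethoxy)phenyl](methoxy)methylidene}chromium F1. Compound 14 is silylated (TBSCl, imidazole) to (3R)-3-(tert-butyldimethylsilyloxy)-6-methylhept-5-en-1-yne F2. The two are heated in THF at 50 °C in an ordinary intermolecular Dötz benzannulation, followed by air, to give 2-[(1R)-1-(tert-butyldimethylsilyloxy)-4-methylpent-3-enyl]-4-methoxy-5,8-bis(methoxymethoxy)naphthalen-1-ol F3.
- PhI(OAc)2 in aqueous MeCN at 0 °C oxidises F3 to the quinone silyl ether 2-[(1R)-1-(tert-butyldimethylsilyloxy)-4-methylpent-3-enyl]-5,8-bis(methoxymethoxy)naphthalene-1,4-dione F4. HF·pyridine in THF then frees 20.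
- Ring A carries the same group on C5 and C8, so either orientation of the alkyne ends in the same quinone.

**Step 10.**
- What may go wrong: under acid the free carbinol oxygen may close onto the protonated prenyl alkene, and ionisation at the carbinol carbon may erode the configuration.
- Fallback, from 20, back at 21. Ring A is unmasked by oxidation instead of hydrolysis. Brief treatment with AgO and aqueous HNO3 in acetone at 0 °C (oxidative dealkylation of a hydroquinone diether) gives 2-[(1R)-1-hydroxy-4-methylpent-3-enyl]naphthalene-1,4,5,8-tetraone F5. This is reduced at once with aqueous Na2S2O4, and air during work-up brings it to 21.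

**Step 12.**
- What may go wrong: the activated acid may lose acetic acid by E1cB elimination, the O-acylisourea may rearrange to the N-acylurea, and DMAP may trigger oligomerisation of the naphthazarin 21.
- Fallback, from 20 and 24, back at 25. The acyl group is put on before the phenols are freed. Compound 20, an ordinary secondary alcohol on a base-tolerant quinone, is acylated with 24 through its 2,4,6-trichlorobenzoyl mixed anhydride (Yamaguchi esterification). This gives (1R)-1-[5,8-bis(methoxymethoxy)-1,4-dioxo-1,4-dihydronaphthalen-2-yl]-4-methylpent-3-enyl 3-acetoxy-3-methylbutanoate F6. Its MOM ethers are then cleaved with NaHSO4·SiO2 in moist CH2Cl2 to give 25.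

**Further compounds**
F1 | step 8 | pentacarbonyl{[2,5-bis(methoxymethoxy)phenyl](methoxy)methylidene}chromium | COC(c1cc(OCOC)ccc1OCOC)=[Cr](=C=O)(=C=O)(=C=O)(=C=O)=C=O
F2 | step 8 | (3R)-3-(tert-butyldimethylsilyloxy)-6-methylhept-5-en-1-yne | CC(C)(C)[Si](C)(C)O[C@H](CC=C(C)C)C#C
F3 | step 8 | 2-[(1R)-1-(tert-butyldimethylsilyloxy)-4-methylpent-3-enyl]-4-methoxy-5,8-bis(methoxymethoxy)naphthalen-1-ol | CC(C)(C)[Si](C)(C)O[C@H](CC=C(C)C)c1cc(OC)c2c(OCOC)ccc(OCOC)c2c1O
F4 | step 8 | 2-[(1R)-1-(tert-butyldimethylsilyloxy)-4-methylpent-3-enyl]-5,8-bis(methoxymethoxy)naphthalene-1,4-dione | CC(C)(C)[Si](C)(C)O[C@H](CC=C(C)C)C1=CC(=O)c2c(OCOC)ccc(OCOC)c2C1=O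
F5 | step 10 | 2-[(1R)-1-hydroxy-4-methylpent-3-enyl]naphthalene-1,4,5,8-tetraone | O[C@H](CC=C(C)C)C1=CC(=O)C2=C(C1=O)C(=O)C=CC2=O
F6 | step 12 | (1R)-1-[5,8-bis(methoxymethoxy)-1,4-dioxo-1,4-dihydronaphthalen-2-yl]-4-methylpent-3-enyl 3-acetoxy-3-methylbutanoate | CC(=O)OC(C)(C)CC(=O)O[C@H](CC=C(C)C)C1=CC(=O)c2c(OCOC)ccc(OCOC)c2C1=O
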